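The vessel is closed and stirred, the gas is held at saturation outside the solution, and both substrates start as a racemate.

in all of them: gas 7.6 mM (held); free catalyst 32 µM; racemization catalyst 0.95 mM
- teal: left-handed substrate 9.5 mM; right-handed substrate 9.5 mM; run made earlier
- grey: left-handed substrate 14 mM; right-handed substrate 14 mM; run made earlier
- flask: left-handed substrate 19 mM; right-handed substrate 19 mM; time 10 h
- teal (time / h: left-handed product / %, right-handed product / %): 0.500: 5, 0; 1.50: 20, 1; 3.00: 35, 7; 4.00: 45, 7; 6.00: 59, 5; 8.00: 69, 8
- grey (time / h: left-handed product / %, right-handed product / %): 1.33: 15, 0; 2.50: 31, 0; 4.00: 40, 3; 5.00: 51, 4; 6.00: 54, 6; 8.00: 65, 7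

(each reading ± 2 percentage points)
- free catalyst is single-handed; left-handed substrate and right-handed substrate are mirror images of each other, charged as a racemate, each of them at the stated concentration
- at the start none of the gas is in solution
- an excess is the difference of the two amounts in percent of their sum
- an excess is below zero if the other one leads
- left-handed product and right-handed product together, in percent of the left-handed substrate and right-handed substrate charged together, at 10 h
- excess of left-handed product over right-handed product in the product at 10 h
- whether the exchange between left-handed substrate and right-handed substrate keeps pace with the reaction: how far the product's excess at 10 h gets from its value without exchange to its value with instant exchange (above 80% keeps pace, below 20% hardly takes part, else lags behind)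

Read the teal and grey runs as a ladder of rates, fastest rung first.

1. Gas enters the solution. [gas] in solution starts at nothing, and in the teal run the left-handed product's pace rises from 10.0 % h⁻¹ to 15.0 % h⁻¹, so the first hour is a start-up.
2. Left-handed substrate reacts. That second pace, taken on its own charge, reads 0.300 h⁻¹.
3. Substrate crosses over. Teal's left-handed product reaches 69%, above the 50% of left-handed substrate charged, so right-handed substrate has been converted into left-handed. Define the tail constant, a pseudo-first-order constant, as the rate at which the two substrates together shrink from 4.00 h to 8.00 h. Teal reads 0.184 h⁻¹ and grey 0.178 h⁻¹, so take 0.181 h⁻¹.
4. Right-handed substrate reacts directly. Teal's average reads 0.0200 h⁻¹, a selectivity factor near 15.0. With instant exchange the two substrates stay equal, so on these readings the product's excess stays at 87.5%. Teal's excess at 8.00 h reads 79.2%, lower than that, so I expect exchange to lag behind.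

My reckoning: the remainder at 8.00 h grows with charge, and extended to this flask it is 33.6%. The tail constant then gives 76.6% converted by 10 h. The excess stands at 79.2% in teal and 80.6% in grey, so I say about the same here.

The forecast gives 72%, 77% and lags behind: “exchange probably lags behind, though this is uncertain”.

The flask gives 77.8% with excess 80.6%, and exchange lags behind, 66% of the way.

    partner + free catalyst + left-handed substrate → free catalyst + left-handed product (k = 36000 M⁻² min⁻¹)
    partner + free catalyst + right-handed substrate → free catalyst + right-handed product (k = 2000 M⁻² min⁻¹)
    left-handed substrate + racemization catalyst ⇌ right-handed substrate + racemization catalyst, rate k3*[racemization catalyst]*[left-handed substrate] forward; the back reaction follows from the equilibrium constant (k = 3.30 M⁻¹ min⁻¹)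
    gas ⇌ partner, rate k4*(csat - [partner]) (kL = 0.0430 min⁻¹)
    2 racemization catalyst ⇌ resting dimer, settled at all times (K = 43.0 M⁻¹)

Among the remaining substrates at 10.0 h, right-handed leads by 48.7%. Running 0.181 h⁻¹ from the flask's 46.3% of substrates at 5.00 h gives 18.7% at 10.0 h, and the flask holds 22.2%. The neighbour with 3.8 mM of racemization catalyst holds 14.8% of substrates at that time, less than the 18.7% that constant gave for the flask.

(The earlier runs and the new flask are calculated with made-up constants, noise included.)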